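**Retrosynthetic overview**
Feature: on ring A (C1–C6) the tetrasubstituted exocyclic alkene C5=C7 holds its CH2OH carbon C8 cis to C6, the ring carbon that carries the arm C9–C10–C11–OH, so C8 and C10 can be the two ends of one bond in a six-membered ring B (C5, C6, C9, C10, C8, C7).
Target ⇐ hydroboration of a C10=C11 vinyl group and 1,2-reduction of a C8 enal ⇐ Grob cleavage of the temporary C8–C10 bond of ring B ⇐ [4+2] addition of acrolein (C9–C11) to the ring-A-fused diene C6=C5–C7(Me)=C8H–OTBS.
Diene ⇐ C5 enol triflate (isopropenyl coupling, hydroboration, oxidation, silyl enolisation) ⇐ Me2CuLi addition with enolate triflation on the (R)-4-methylcyclohexenone that bears the C16 chain on its β-carbon; this sets quaternary C1.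
That enone ⇐ (R)-4-methylcyclohex-2-enone (organocatalytic Michael addition, aldol condensation) + C16 Grignard reagent (conjugate addition, reoxidation); the chain ⇐ alkyne from (S)-citronellal + dibromide from 5-bromo-2-methylpent-2-ene (alkenyl–allyl coupling).
Ring order: ring A first (step 6), temporary ring B second (step 14), ring B opened again in step 17.

Key step: step 14

Remark on labels: target numbering is used for all ring compounds: C1 quaternary (methyl and chain), C2 CHMe, C3, C4, C5, C6; C7 alkylidene carbon, C8 its oxygenated carbon; C9–C11 the arm on C6. In the 4-methylcyclohexenone the carbonyl carbon is the later C5, Cα is C6, Cβ is C1 and the CHMe carbon is C2. "C16 chain" means (3E,6E,8S)-4,8,12-trimethyltrideca-3,6,11-trien-1-yl.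
Assumption: the (S)-configured prolinol ether of step 5 is taken to give the (R)-aldehyde, as the steric-shielding enamine model predicts; the mirror-image catalyst would be used if the sense proved opposite.

Step 1
Reactants: 1 (S)-citronellal [(3S)-3,7-dimethyloct-6-enal]
Product: 3 (3S)-3,7-dimethyloct-6-en-1-yne, via alkenyl nonaflate 2 (not isolated)
Conditions: C4F9SO2F, phosphazene base P2-Et, DMF, −30 °C → rt
Reagents that add atoms: none
Why: Known one-pot conversion of an enolisable aldehyde into a terminal alkyne: the phosphazene base forms the enolate, C4F9SO2F traps it on oxygen as alkenyl nonaflate 2, and a second equivalent of base eliminates nonaflate (β-elimination), while C3 is never deprotonated and should keep its S configuration.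

Step 2
Reactants: 4 5-bromo-2-methylpent-2-ene
Product: 5 (2E)-5-bromo-2-methylpent-2-en-1-ol
Conditions: SeO2 (0.5 equiv), t-BuOOH, CH2Cl2, 0 °C → rt
Reagents that add atoms: selenium dioxide, O=[Se]=O (delivers the oxygen atom and is reoxidised by tert-butyl hydroperoxide, CC(C)(C)OO)
Why: Riley-type allylic oxidation (ene reaction of SeO2, then [2,3]-sigmatropic shift of the allylseleninic acid) attacks the methyl group trans to the chain of a trisubstituted alkene, so the E allylic alcohol should form, and the primary bromide is inert.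

Step 3
Reactants: 5 (2E)-5-bromo-2-methylpent-2-en-1-ol
Product: 6 (2E)-1,5-dibromo-2-methylpent-2-ene
Conditions: CBr4, PPh3, CH2Cl2, 0 °C
Reagents that add atoms: carbon tetrabromide, BrC(Br)(Br)Br
Why: Appel reaction: the alkoxyphosphonium ion is displaced by bromide at the primary allylic carbon without transposition, and the alkene geometry is untouched.

Step 4
Reactants: 3 (3S)-3,7-dimethyloct-6-en-1-yne; 6 (2E)-1,5-dibromo-2-methylpent-2-ene
Product: 8 (3E,6E,8S)-1-bromo-4,8,12-trimethyltrideca-3,6,11-triene, via alkenylzirconocene chloride 7 (not isolated)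
Conditions: Cp2Zr(H)Cl, THF, rt; then 6, Pd(PPh3)4 (5 mol%), THF, rt
Reagents that add atoms: none
Why: Hydrozirconation adds Zr–H syn with zirconium on the terminal carbon, giving the E alkenylzirconocene 7, which undergoes Negishi-type Pd-catalysed alkenyl–allyl coupling at the allylic C–Br bond only (the primary alkyl bromide does not add oxidatively), bonding at the unsubstituted allyl terminus with retention of both alkene geometries.

Step 5
Reactants: 9 propanal; 10 but-3-en-2-one (methyl vinyl ketone)
Product: 11 (2R)-2-methyl-5-oxohexanal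
Conditions: (S)-2-[methoxy(diphenyl)methyl]pyrrolidine (5 mol%), ethyl 3,4-dihydroxybenzoate (20 mol%), neat, 4 °C
Reagents that add atoms: none
Why: Enamine-catalysed asymmetric Michael addition: the E enamine of propanal is shielded on one face by the methoxydiphenylmethyl group of the (S)-catalyst and should add to the enone through the open face to set the R centre.

Step 6
Reactants: 11 (2R)-2-methyl-5-oxohexanal
Product: 13 (4R)-4-methylcyclohex-2-en-1-one, via aldol 12 (not isolated)
Conditions: LiOH (cat.), i-PrOH, rt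
Reagents that add atoms: none
Why: Intramolecular aldol condensation (6-enolexo addition of the methyl ketone enolate to the aldehyde, then E1cB loss of water) closes ring A, and the stereocentre ends up γ to the carbonyl, where it is much less prone to epimerise.

Step 7
Reactants: 8 (3E,6E,8S)-1-bromo-4,8,12-trimethyltrideca-3,6,11-triene; 13 (4R)-4-methylcyclohex-2-en-1-one
Product: 15 trimethyl{[(3S,4R)-4-methyl-3-(C16 chain)cyclohex-1-en-1-yl]oxy}silane (chain trans to methyl), via Grignard reagent 14 (not isolated)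
Conditions: 8, Mg, THF, rt, used at once; then 13, CuBr·SMe2 (5 mol%), TMSCl, HMPA, THF, −78 °C
Reagents that add atoms: chlorotrimethylsilane, C[Si](C)(C)Cl
Why: Copper-catalysed, TMSCl-accelerated conjugate addition of the Grignard reagent delivers the chain to the β-carbon (the later C1) anti to the C2 methyl and traps the enolate regiospecifically as its silyl ether; the new centre at C1 is erased in step 8.

Step 8
Reactants: 15 trimethyl{[(3S,4R)-4-methyl-3-(C16 chain)cyclohex-1-en-1-yl]oxy}silane
Product: 16 (4R)-4-methyl-3-(C16 chain)cyclohex-2-en-1-one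
Conditions: Pd(OAc)2 (1.05 equiv), MeCN, rt
Reagents that add atoms: none
Why: Saegusa–Ito oxidation: the silyl enol ether gives a palladium enolate whose β-hydride elimination toward C1 restores the enone, now with the chain on the β-carbon, without touching C2.

Step 9
Reactants: 16 (4R)-4-methyl-3-(C16 chain)cyclohex-2-en-1-one
Product: 18 (3R,4R)-3,4-dimethyl-3-(C16 chain)cyclohex-1-en-1-yl trifluoromethanesulfonate (C1 R and C2 R in target labels; methyl groups trans), via lithium enolate 17 (not isolated)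
Conditions: Me2CuLi (from MeLi and CuI), Et2O, −20 → 0 °C; then PhNTf2, THF, 0 °C → rt
Reagents that add atoms: lithium dimethylcuprate, [Li+].C[Cu-]C; N-phenylbis(trifluoromethanesulfonimide), O=S(=O)(N(c1ccccc1)S(=O)(=O)C(F)(F)F)C(F)(F)F
Why: Conjugate addition of Me2CuLi forms the quaternary C1: allylic 1,2-strain with the C1 chain holds the C2 methyl pseudoaxial and the cuprate attacks axially on the opposite face, so the two methyl groups should end up trans (C1 R), and the regiodefined enolate is trapped on oxygen by PhNTf2 as the C5 enol triflate.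

Step 10
Reactants: 18 (3R,4R)-3,4-dimethyl-3-(C16 chain)cyclohex-1-en-1-yl trifluoromethanesulfonate
Product: 19 (3R,4R)-3,4-dimethyl-1-(prop-1-en-2-yl)-3-(C16 chain)cyclohex-1-ene
Conditions: isopropenylboronic acid pinacol ester, Pd(dppf)Cl2 (5 mol%), K3PO4 (aq), THF, 50 °C
Reagents that add atoms: 2-isopropenyl-4,4,5,5-tetramethyl-1,3,2-dioxaborolane, CC(=C)B1OC(C)(C)C(C)(C)O1
Why: Suzuki–Miyaura coupling of the alkenyl triflate with the alkenylboronate forms the C5–C7 bond and gives the 2-substituted 1,3-diene; no stereocentre is affected.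

Step 11
Reactants: 19 (3R,4R)-3,4-dimethyl-1-(prop-1-en-2-yl)-3-(C16 chain)cyclohex-1-ene
Product: 21 2-[(3R,4R)-3,4-dimethyl-3-(C16 chain)cyclohex-1-en-1-yl]propan-1-ol (both C7 epimers), via B-alkyl-9-BBN 20 (not isolated)
Conditions: 9-BBN (1.3 equiv), THF, 0 °C → rt; then NaOH (aq), H2O2, 0 °C
Reagents that add atoms: hydrogen peroxide, OO
Why: Hydroboration with 9-BBN is far faster at a 1,1-disubstituted terminal alkene than at the trisubstituted and trans-disubstituted alkenes of ring and chain and places boron on the terminal carbon C8; oxidation gives the primary alcohol, and the uncontrolled C7 centre is erased in step 13.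

Step 12
Reactants: 21 2-[(3R,4R)-3,4-dimethyl-3-(C16 chain)cyclohex-1-en-1-yl]propan-1-ol
Product: 22 2-[(3R,4R)-3,4-dimethyl-3-(C16 chain)cyclohex-1-en-1-yl]propanal (both C7 epimers)
Conditions: Dess–Martin periodinane, NaHCO3, CH2Cl2, 0 °C
Reagents that add atoms: none
Why: Dess–Martin oxidation under buffered, non-enolising conditions should give the β,γ-unsaturated aldehyde without migration of the C5=C6 double bond into conjugation.

Step 13
Reactants: 22 2-[(3R,4R)-3,4-dimethyl-3-(C16 chain)cyclohex-1-en-1-yl]propanal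
Product: 23 tert-butyl({(1E)-2-[(3R,4R)-3,4-dimethyl-3-(C16 chain)cyclohex-1-en-1-yl]prop-1-en-1-yl}oxy)dimethylsilane
Conditions: TBSOTf, Et3N, CH2Cl2, −78 → 0 °C
Reagents that add atoms: tert-butyldimethylsilyl trifluoromethanesulfonate, CC(C)(C)[Si](C)(C)OS(=O)(=O)C(F)(F)F
Why: Soft enolisation (O-silylation, then removal of the only α-hydrogen, at C7, by Et3N) gives the 1-silyloxy diene with fixed regiochemistry; the E isomer, with the silyloxy group away from ring A, should prevail because the Z isomer suffers allylic 1,3-strain, and any Z isomer, inert in step 14, is hydrolysed back to 22.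

Step 14
Reactants: 23 tert-butyl({(1E)-2-[(3R,4R)-3,4-dimethyl-3-(C16 chain)cyclohex-1-en-1-yl]prop-1-en-1-yl}oxy)dimethylsilane; 24 acrolein
Product: 25 (2S,3S,7R,8R,8aS)-3-[(tert-butyldimethylsilyl)oxy]-4,7,8-trimethyl-8-(C16 chain)-1,2,3,5,6,7,8,8a-octahydronaphthalene-2-carbaldehyde (endo adduct; C6 S, C8 S, C10 S in target labels)
Conditions: 24 (5 equiv), 2,6-di-tert-butyl-4-methylphenol (cat.), toluene, 60 °C, sealed tube
Reagents that add atoms: none
Why: The electron-rich diene, which reaches its s-cis form easily because C5 and C7 both carry substituents, adds acrolein in a concerted, asynchronous suprafacial [4+2] cycloaddition in which the C6–C9 bond leads and the C8–C10 bond follows. The closest known reaction type is the thermal Diels–Alder reaction of 1-(trialkylsilyloxy)buta-1,3-dienes with acrolein, which gives the ortho adduct. Ring B (C5, C6, C9, C10, C8, C7) is closed by intermolecular [4+2] annulation, both σ bonds forming in one step, and is fused to ring A at C5–C6. C6 is set by π-facial selection under control of C1 and C2: the lower face of C6 is screened in either half-chair of ring A, by the pseudoaxial C16 chain when the C2 methyl is equatorial and by the then axial C2 methyl (1,3-syn-axial to the incoming carbon) after ring inversion, so acrolein should bond on the face that carries the C1 methyl; C8 and C10 follow from the E enol ether and the endo transition state, and both are erased later. The step needs this facial selectivity and the ortho orientation, the latter secured by the donor oxygen on C8 and by the fact that the unsubstituted CH2 of acrolein meets the hindered C6. Since C6 and C8 become members of the same six-membered ring, the C5=C7 bond formed between them can only have C8 on the C6 side, for the endo as for the exo adduct.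

Step 15
Reactants: 25 (2S,3S,7R,8R,8aS)-3-[(tert-butyldimethylsilyl)oxy]-4,7,8-trimethyl-8-(C16 chain)-1,2,3,5,6,7,8,8a-octahydronaphthalene-2-carbaldehyde
Product: 26 [(2R,3S,7R,8R,8aS)-3-[(tert-butyldimethylsilyl)oxy]-4,7,8-trimethyl-8-(C16 chain)-1,2,3,5,6,7,8,8a-octahydronaphthalen-2-yl]methanol
Conditions: NaBH4, THF/MeOH, −20 → 0 °C, on the crude adduct
Reagents that add atoms: none
Why: Chemoselective hydride reduction of the aldehyde at low temperature, carried out before β-elimination of silanol can occur; no stereocentre is formed (the descriptor at C10 changes only because the priorities change).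

Step 16
Reactants: 26 [(2R,3S,7R,8R,8aS)-3-[(tert-butyldimethylsilyl)oxy]-4,7,8-trimethyl-8-(C16 chain)-1,2,3,5,6,7,8,8a-octahydronaphthalen-2-yl]methanol
Product: 27 [(2R,3S,7R,8R,8aS)-3-[(tert-butyldimethylsilyl)oxy]-4,7,8-trimethyl-8-(C16 chain)-1,2,3,5,6,7,8,8a-octahydronaphthalen-2-yl]methyl 4-methylbenzenesulfonate
Conditions: TsCl, Et3N, 4-(dimethylamino)pyridine (cat.), CH2Cl2, 0 °C → rt
Reagents that add atoms: p-toluenesulfonyl chloride, Cc1ccc(cc1)S(=O)(=O)Cl
Why: Sulfonylation of the primary alcohol installs the nucleofuge at C11; the hindered secondary oxygen at C8 stays silylated.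

Step 17
Reactants: 27 [(2R,3S,7R,8R,8aS)-3-[(tert-butyldimethylsilyl)oxy]-4,7,8-trimethyl-8-(C16 chain)-1,2,3,5,6,7,8,8a-octahydronaphthalen-2-yl]methyl 4-methylbenzenesulfonate
Product: 29 (2Z)-2-[(2S,3R,4R)-3,4-dimethyl-2-(prop-2-en-1-yl)-3-(C16 chain)cyclohexylidene]propanal, via hydroxy tosylate 28 (not isolated)
Conditions: TBAF, THF, 0 °C → rt
Reagents that add atoms: none
Why: Grob fragmentation of a 1,3-diol monosulfonate: fluoride frees the C8 oxygen, rotation about C10–C11 places the C11–OTs bond anti-periplanar to C8–C10, and the alkoxide expels tosylate with cleavage of that bond only, giving the C8 aldehyde and the C10=C11 alkene; the Z geometry of C5=C7 is inherited from ring B and C6 is not touched.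

Step 18
Reactants: 29 (2Z)-2-[(2S,3R,4R)-3,4-dimethyl-2-(prop-2-en-1-yl)-3-(C16 chain)cyclohexylidene]propanal
Product: 30 (2Z)-2-[(2S,3R,4R)-3,4-dimethyl-2-(prop-2-en-1-yl)-3-(C16 chain)cyclohexylidene]propan-1-ol
Conditions: NaBH4, CeCl3·7H2O, MeOH, −40 °C, directly after step 17
Reagents that add atoms: none
Why: Luche reduction should give clean 1,2-reduction of the hindered enal at low temperature, which also ends the risk of Z to E isomerisation through the dienolate; no stereocentre is formed.

Step 19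
Reactants: 30 (2Z)-2-[(2S,3R,4R)-3,4-dimethyl-2-(prop-2-en-1-yl)-3-(C16 chain)cyclohexylidene]propan-1-ol
Product: 32 3-[(1S,2R,3R,6Z)-6-(1-hydroxypropan-2-ylidene)-2,3-dimethyl-2-(C16 chain)cyclohexyl]propan-1-ol (CNP0327981.1), via bis(9-BBN) adduct 31 (not isolated)
Conditions: 9-BBN (3 equiv), THF, 0 °C → rt; then NaOH (aq), H2O2, 0 °C
Reagents that add atoms: hydrogen peroxide, OO
Why: 9-BBN hydroborates the monosubstituted terminal alkene far faster than the tri- and tetrasubstituted and trans-disubstituted alkenes and places boron on C11, the free hydroxyl group consuming one equivalent as a borinate; alkaline peroxide then gives the primary alcohol and frees the allylic one.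

**Compound list**
1 | (S)-citronellal, (3S)-3,7-dimethyloct-6-enal | CC(C)=CCC[C@H](C)CC=O | starting material
2 | (3S)-3,7-dimethylocta-1,6-dien-1-yl nonafluorobutane-1-sulfonate (E/Z mixture) | CC(C)=CCC[C@H](C)C=COS(=O)(=O)C(F)(F)C(F)(F)C(F)(F)C(F)(F)F | intermediate (not isolated)
3 | (3S)-3,7-dimethyloct-6-en-1-yne | CC(C)=CCC[C@H](C)C#C | intermediate
4 | 5-bromo-2-methylpent-2-ene | CC(C)=CCCBr | starting material
5 | (2E)-5-bromo-2-methylpent-2-en-1-ol | OC/C(C)=C/CCBr | intermediate
6 | (2E)-1,5-dibromo-2-methylpent-2-ene | BrC/C(C)=C/CCBr | intermediate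
7 | chlorobis(cyclopentadienyl)[(1E,3S)-3,7-dimethylocta-1,6-dien-1-yl]zirconium | CC(C)=CCC[C@H](C)/C=C/[Zr](Cl)(C1C=CC=C1)C1C=CC=C1 | intermediate (not isolated)
8 | (3E,6E,8S)-1-bromo-4,8,12-trimethyltrideca-3,6,11-triene | CC(C)=CCC[C@H](C)/C=C/C/C(C)=C/CCBr | intermediate
9 | propanal | CCC=O | starting material
10 | but-3-en-2-one (methyl vinyl ketone) | CC(=O)C=C | starting material
11 | (2R)-2-methyl-5-oxohexanal | C[C@@H](C=O)CCC(C)=O | intermediate
12 | (4R)-3-hydroxy-4-methylcyclohexan-1-one (both C3 epimers) | C[C@@H]1CCC(=O)CC1O | intermediate (not isolated)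
13 | (4R)-4-methylcyclohex-2-en-1-one | C[C@H]1C=CC(=O)CC1 | intermediate
14 | [(3E,6E,8S)-4,8,12-trimethyltrideca-3,6,11-trien-1-yl]magnesium bromide | CC(C)=CCC[C@H](C)/C=C/C/C(C)=C/CC[Mg]Br | intermediate (not isolated)
15 | trimethyl{[(3S,4R)-4-methyl-3-[(3E,6E,8S)-4,8,12-trimethyltrideca-3,6,11-trien-1-yl]cyclohex-1-en-1-yl]oxy}silane (chain and methyl trans) | CC(C)=CCC[C@H](C)/C=C/C/C(C)=C/CC[C@@H]1C=C(O[Si](C)(C)C)CC[C@H]1C | intermediate
16 | (4R)-4-methyl-3-[(3E,6E,8S)-4,8,12-trimethyltrideca-3,6,11-trien-1-yl]cyclohex-2-en-1-one | CC(C)=CCC[C@H](C)/C=C/C/C(C)=C/CCC1=CC(=O)CC[C@H]1C | intermediate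
17 | lithium (3R,4R)-3,4-dimethyl-3-[(3E,6E,8S)-4,8,12-trimethyltrideca-3,6,11-trien-1-yl]cyclohex-1-en-1-olate | CC(C)=CCC[C@H](C)/C=C/C/C(C)=C/CC[C@]1(C)[C@H](C)CCC(O[Li])=C1 | intermediate (not isolated)
18 | (3R,4R)-3,4-dimethyl-3-[(3E,6E,8S)-4,8,12-trimethyltrideca-3,6,11-trien-1-yl]cyclohex-1-en-1-yl trifluoromethanesulfonate | CC(C)=CCC[C@H](C)/C=C/C/C(C)=C/CC[C@]1(C)[C@H](C)CCC(OS(=O)(=O)C(F)(F)F)=C1 | intermediate
19 | (3R,4R)-3,4-dimethyl-1-(prop-1-en-2-yl)-3-[(3E,6E,8S)-4,8,12-trimethyltrideca-3,6,11-trien-1-yl]cyclohex-1-ene | CC(C)=CCC[C@H](C)/C=C/C/C(C)=C/CC[C@]1(C)[C@H](C)CCC(C(C)=C)=C1 | intermediate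
20 | 9-{2-[(3R,4R)-3,4-dimethyl-3-(C16 chain)cyclohex-1-en-1-yl]propyl}-9-borabicyclo[3.3.1]nonane (both C7 epimers) | CC(C)=CCC[C@H](C)/C=C/C/C(C)=C/CC[C@]1(C)[C@H](C)CCC(C(C)CB2C3CCCC2CCC3)=C1 | intermediate (not isolated)
21 | 2-[(3R,4R)-3,4-dimethyl-3-(C16 chain)cyclohex-1-en-1-yl]propan-1-ol (both C7 epimers) | CC(C)=CCC[C@H](C)/C=C/C/C(C)=C/CC[C@]1(C)[C@H](C)CCC(C(C)CO)=C1 | intermediate
22 | 2-[(3R,4R)-3,4-dimethyl-3-(C16 chain)cyclohex-1-en-1-yl]propanal (both C7 epimers) | CC(C)=CCC[C@H](C)/C=C/C/C(C)=C/CC[C@]1(C)[C@H](C)CCC(C(C)C=O)=C1 | intermediate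
23 | tert-butyl({(1E)-2-[(3R,4R)-3,4-dimethyl-3-(C16 chain)cyclohex-1-en-1-yl]prop-1-en-1-yl}oxy)dimethylsilane | CC(C)=CCC[C@H](C)/C=C/C/C(C)=C/CC[C@]1(C)[C@H](C)CCC(=C1)/C(C)=C/O[Si](C)(C)C(C)(C)C | intermediate (key-step precursor)
24 | acrolein (prop-2-enal) | C=CC=O | starting material
25 | (2S,3S,7R,8R,8aS)-3-[(tert-butyldimethylsilyl)oxy]-4,7,8-trimethyl-8-(C16 chain)-1,2,3,5,6,7,8,8a-octahydronaphthalene-2-carbaldehyde | CC(C)=CCC[C@H](C)/C=C/C/C(C)=C/CC[C@]1(C)[C@H](C)CCC2=C(C)[C@@H](O[Si](C)(C)C(C)(C)C)[C@@H](C=O)C[C@@H]12 | intermediate (key-step product)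
26 | [(2R,3S,7R,8R,8aS)-3-[(tert-butyldimethylsilyl)oxy]-4,7,8-trimethyl-8-(C16 chain)-1,2,3,5,6,7,8,8a-octahydronaphthalen-2-yl]methanol | CC(C)=CCC[C@H](C)/C=C/C/C(C)=C/CC[C@]1(C)[C@H](C)CCC2=C(C)[C@@H](O[Si](C)(C)C(C)(C)C)[C@@H](CO)C[C@@H]12 | intermediate
27 | [(2R,3S,7R,8R,8aS)-3-[(tert-butyldimethylsilyl)oxy]-4,7,8-trimethyl-8-(C16 chain)-1,2,3,5,6,7,8,8a-octahydronaphthalen-2-yl]methyl 4-methylbenzenesulfonate | CC(C)=CCC[C@H](C)/C=C/C/C(C)=C/CC[C@]1(C)[C@H](C)CCC2=C(C)[C@@H](O[Si](C)(C)C(C)(C)C)[C@@H](COS(=O)(=O)c3ccc(C)cc3)C[C@@H]12 | intermediate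
28 | [(2R,3S,7R,8R,8aS)-3-hydroxy-4,7,8-trimethyl-8-(C16 chain)-1,2,3,5,6,7,8,8a-octahydronaphthalen-2-yl]methyl 4-methylbenzenesulfonate (reacts as its alkoxide) | CC(C)=CCC[C@H](C)/C=C/C/C(C)=C/CC[C@]1(C)[C@H](C)CCC2=C(C)[C@@H](O)[C@@H](COS(=O)(=O)c3ccc(C)cc3)C[C@@H]12 | intermediate (not isolated)
29 | (2Z)-2-[(2S,3R,4R)-3,4-dimethyl-2-(prop-2-en-1-yl)-3-(C16 chain)cyclohexylidene]propanal | CC(C)=CCC[C@H](C)/C=C/C/C(C)=C/CC[C@]1(C)[C@H](C)CC/C(=C(\C)C=O)[C@H]1CC=C | intermediate
30 | (2Z)-2-[(2S,3R,4R)-3,4-dimethyl-2-(prop-2-en-1-yl)-3-(C16 chain)cyclohexylidene]propan-1-ol | CC(C)=CCC[C@H](C)/C=C/C/C(C)=C/CC[C@]1(C)[C@H](C)CC/C(=C(\C)CO)[C@H]1CC=C | intermediate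
31 | O,C-bis(9-borabicyclo[3.3.1]nonan-9-yl) derivative of 30 (boron on C11 and on the C8 oxygen) | CC(C)=CCC[C@H](C)/C=C/C/C(C)=C/CC[C@]1(C)[C@H](C)CC/C(=C(\C)COB2C3CCCC2CCC3)[C@H]1CCCB4C5CCCC4CCC5 | intermediate (not isolated)
32 | 3-[(1S,2R,3R,6Z)-6-(1-hydroxypropan-2-ylidene)-2,3-dimethyl-2-[(3E,6E,8S)-4,8,12-trimethyltrideca-3,6,11-trien-1-yl]cyclohexyl]propan-1-ol (CNP0327981.1) | CC(C)=CCC[C@H](C)/C=C/C/C(C)=C/CC[C@]1(C)[C@H](C)CC/C(=C(\C)CO)[C@H]1CCCO | target

**Step count**
Total: 19 steps. Longest linear sequence: 16 steps (steps 2, 3, 4, then 7 to 19, from 5-bromo-2-methylpent-2-ene); the branches from (S)-citronellal and from propanal are 15 steps each.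

**The three steps most likely to fail**

Step 14 (cycloaddition). The π-facial discrimination at C6 may be too weak if both half-chairs of ring A react, and bond formation at the neopentyl-type C6 terminus may be slow enough for acrolein to polymerise or the silyl enol ether to hydrolyse first. The fallback moves facial control from ring A to the dienophile. Setting out from 23, the acrylimide (R)-3-acryloyl-4-benzyl-1,3-oxazolidin-2-one (C=CC(=O)N1[C@H](Cc2ccccc2)COC1=O) is activated as its chelate with Et2AlCl in CH2Cl2 at −78 °C. The chelated, s-cis imide reacts endo on its face remote from the benzyl group, and through the endo relationship this decides which face of the diene is used; the auxiliary enantiomer is the one whose sense matches the preference of ring A. This should give the (4R)-4-benzyl-3-acyl-oxazolidinone adduct F1. LiBH4 in THF/MeOH then removes the auxiliary reductively and gives alcohol 26, where the route is rejoined (step 15 is not needed).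

Step 17 (fragmentation). The C8 alkoxide may close onto C11 to give a cis-fused oxetane instead of cleaving C8–C10, since oxygen and the CH2OTs group are cis in the endo adduct; the basic fluoride medium may also isomerise the Z enal or epimerise C6 through the dienolate. The fallback reverses the polarity of the fragmentation so that no alkoxide is present. From 27, displacement of the tosylate with Bu3SnLi (THF, −78 → 0 °C) gives the C11 tributylstannane F2. TBAF buffered with AcOH removes the silyl group and gives the γ-stannyl alcohol F3. Pb(OAc)4 in benzene at rt then effects the tin-directed oxidative 1,4-fragmentation, in which the oxygen is oxidised and tin leaves as the electrofuge, and gives enal 29, where the route is rejoined.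

Step 11 (hydroboration). 9-BBN may react too slowly with the isopropenyl group of the hindered conjugated diene, so that hydroboration of the chain alkenes competes and the selectivity is lost. The fallback builds the C7–C8 unit by carbonyl homologation instead. From 18, Stille coupling with tributyl(1-ethoxyvinyl)stannane (Pd(PPh3)4, LiCl, THF, 65 °C) gives the ethoxy diene F4, which dilute HCl hydrolyses to the methyl ketone F5. Wittig reaction with Ph3P=CHOMe (from (methoxymethyl)triphenylphosphonium chloride and KOt-Bu, THF, 0 °C) gives the methoxy diene F6 as an E/Z mixture. Brief hydrolysis with oxalic acid in wet THF, with kinetic protonation at C7, gives aldehyde 22, where the route is rejoined.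

**Further compounds**
F1 | step 14 | (4R)-4-benzyl-3-{[(2S,3S,7R,8R,8aS)-3-[(tert-butyldimethylsilyl)oxy]-4,7,8-trimethyl-8-(C16 chain)-1,2,3,5,6,7,8,8a-octahydronaphthalen-2-yl]carbonyl}-1,3-oxazolidin-2-one | CC(C)=CCC[C@H](C)/C=C/C/C(C)=C/CC[C@]1(C)[C@H](C)CCC2=C(C)[C@@H](O[Si](C)(C)C(C)(C)C)[C@@H](C(=O)N3[C@H](Cc4ccccc4)COC3=O)C[C@@H]12
F2 | step 17 | tributyl{[3-[(tert-butyldimethylsilyl)oxy]-4,7,8-trimethyl-8-(C16 chain)-1,2,3,5,6,7,8,8a-octahydronaphthalen-2-yl]methyl}stannane (configuration of 27 retained) | CC(C)=CCC[C@H](C)/C=C/C/C(C)=C/CC[C@]1(C)[C@H](C)CCC2=C(C)[C@@H](O[Si](C)(C)C(C)(C)C)[C@@H](C[Sn](CCCC)(CCCC)CCCC)C[C@@H]12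
F3 | step 17 | 3-[(tributylstannyl)methyl]-1,7,8-trimethyl-8-(C16 chain)-octahydronaphthalen-2-ol, the γ-stannyl alcohol from F2 (configuration retained) | CC(C)=CCC[C@H](C)/C=C/C/C(C)=C/CC[C@]1(C)[C@H](C)CCC2=C(C)[C@@H](O)[C@@H](C[Sn](CCCC)(CCCC)CCCC)C[C@@H]12
F4 | step 11 | (3R,4R)-1-(1-ethoxyethenyl)-3,4-dimethyl-3-(C16 chain)cyclohex-1-ene | CC(C)=CCC[C@H](C)/C=C/C/C(C)=C/CC[C@]1(C)[C@H](C)CCC(C(=C)OCC)=C1
F5 | step 11 | 1-[(3R,4R)-3,4-dimethyl-3-(C16 chain)cyclohex-1-en-1-yl]ethan-1-one | CC(C)=CCC[C@H](C)/C=C/C/C(C)=C/CC[C@]1(C)[C@H](C)CCC(C(C)=O)=C1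
F6 | step 11 | (3R,4R)-1-(1-methoxyprop-1-en-2-yl)-3,4-dimethyl-3-(C16 chain)cyclohex-1-ene (E/Z mixture) | CC(C)=CCC[C@H](C)/C=C/C/C(C)=C/CC[C@]1(C)[C@H](C)CCC(C(C)=COC)=C1
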